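The constants used here come from no measurement; the rest is arithmetic.

At early times the substrate meets a small loading of free catalyst, yet the binding step, counting its forward rate with no way back and the other concentrations held at their charge, has a half-life of 0.26 min, far shorter than the 1.0 h of the run.

substrate 0.050 M; free catalyst 0.05 mol%; time 1.0 h

    catalyst intermediate A ⇌ catalyst intermediate B (K1 = 2.0, k1 = 1300 s⁻¹)
    substrate + free catalyst ⇌ catalyst intermediate A (K2 = 14 L mol⁻¹, k2 = 1800 L mol⁻¹ s⁻¹)
    crystals ⇌ product, rate k3*(cs3 - [product]) while solid is left; crystals form when [product] > cs3 (cs3 = 17 mM, k3 = 0.32 s⁻¹)
    catalyst intermediate B ⇌ free catalyst + product (K4 = 0.46 M, k4 = 2100 s⁻¹)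

- amounts and yields of product count crystals too
- given per volume of solution although it is solid: crystals
- the reaction counts as stopped when no species that holds the substrate changes by six tenths of a point or more over the second half of the time
- run time (flask): 1.0 h

1. which holds at 1.0 h: what has brought the reaction to rest, or that it has not come to rest (forward and back rates have come level / it is still moving / no working catalyst is left / all of the substrate has reacted)
2. share of the substrate used up at 1.0 h
3. product at 1.0 h, in percent of the substrate charged

The other two cycle steps have forward constants of 1300 s⁻¹ and 2100 s⁻¹, larger than the 90.0 s⁻¹ of binding at the charged substrate. So two colleagues at the board expect this flask to reach rest by the reading, and they argue over where it stops. They share one number: go round the cycle and the catalyst cancels, so the product of the equilibrium constants of the cycle steps, the overall constant 12.9, gives [product]/[substrate] in solution at rest.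

The first colleague keeps the whole charge dissolved, so that [substrate] and [product] share it in that ratio, and conversion is 92.8%.

The second puts that answer back in. It asks for [product] of 46.4 mM, more than the solubility of 17 mM, so crystals must form, and the crystal step has a characteristic time 1/k3 of 3.12 s, far shorter than the run. At rest with solid left, [product] stands at 17 mM, and going round again with that value gives [substrate] of 1.32 mM, which is 2.64% of the charge, and a conversion of 97.4%.

I side with the second. One more round changes little: the catalyst can hold at most 0.05 mol% of the charge, less than the 2.64% left, so I take product equal to conversion.

The forecast says forward and back rates have come level, with conversion 97.4% and product 97.4%: “Crystals remain and pin dissolved product at 17 mM”.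

The simulation gives forward and back rates have come level, with conversion 97.4% and product 97.4%; at 1.00 h this flask holds crystals amounting to 63.4% of the charge.

The first colleague's ground is the neighbouring flask, with the same loading and time but 0.013 M of substrate. The overall constant is unchanged, and the dissolved reckoning now asks for [product] of 12.1 mM, less than the solubility of 17 mM. So no crystals are expected there, and the ratio gives a conversion of 92.8%, leaving 7.20% of the substrate. The simulated neighbouring flask converts 92.8%, and at 1.00 h it holds crystals of 0% and 7.2% of its substrate.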